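Remark on the chemistry: atom labels C1–C15 are those of germacranolide numbering of the target (ring C1…C10, lactone O–C6 / C12(=O) / C11(=C13) / C7, C14 on C10, C15 on C4). Nerol is used as its commercial acetate 1; compounds 11, 16 and 20 are taken as purchased.

## Analysis of the target

The target is a cis,cis-germacranolide: a ten-membered carbocycle whose two trisubstituted ring alkenes (C1=C10 and C4=C5) are both Z, fused trans at C6–C7 to an α-methylene-γ-butyrolactone (O–C6, C12 carbonyl, exocyclic C11=C13). Four contiguous stereocenters run C6 (R), C7 (S), C8 (S), C9 (R): H6 and H7 are trans on the lactone, C8 carries the angelate, and C9 carries a free allylic hydroxyl that is 8,9-anti to it. C10 bears the primary allylic C14 alcohol and C4 the C15 methyl group. The sensitive groups are the exocyclic enoate of the lactone (a Michael acceptor), the angelate (it isomerises to the tiglate and can migrate to a neighbouring free hydroxyl), the allylic C6–O bond of the lactone, and the two Z alkenes. The difficulty is to close a ten-membered ring containing two cis alkenes while four adjacent stereocenters and three differently treated oxygens (acylated O8, free O9 and O14) are kept in order. The feature used is that C9 is an allylic carbinol lying between C10 of the Z C1=C10 alkene and the acyloxy-bearing C8. The ring bond C9–C10 can therefore be made by adding a geometry-defined C10 alkenyl metal to a C9 aldehyde, which closes the ring and creates C9 in one operation under conditions that spare lactone and ester.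

## Retrosynthetic reasoning

27 from 26. The last bond cut is the O14–Si bond. C14 stays silylated to the end because C9 has to be oxidised to an aldehyde while C14 is present, and a fluoride-labile ether can be removed without touching the angelate or the lactone.

26 from 24 (through 25). The ring bond C9–C10 is cut. It is the only ring bond that joins an sp2 carbon of fixed geometry to a carbinol carbon, so the cut turns the ring into a Z alkenyl iodide and an aldehyde, two groups that coexist with an ester and a lactone. Cuts at C2–C3, C5–C6 or C7–C8 would call for carbanion or enolate chemistry that the acyl groups do not survive, or would leave stereocenters to be set on a floppy ring. The gain is that the ring and the fourth stereocenter appear together; the forward step must beat intermolecular coupling and deliver 9R.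

24 from 23 from 22. The C9 aldehyde is traced to the primary alcohol and this to its 4-methoxybenzyl ether. That ether is cleaved oxidatively at neutral pH, so the angelate on O8 is given no acid or base with which to migrate to O9, and it is orthogonal to the O14 silyl ether.

22 from 19 and 20. The O8–acyl bond is cut. The angelate goes on late, onto the only free hydroxyl and after every basic step, because of its tendency to isomerise.

19 from 17 (through 18). Two bonds of the lactone are cut: C11=C13 (one-carbon Horner–Wadsworth–Emmons olefination) and C7–C11. With C12 already attached to O6 as a phosphonoacetate, the C11 carbanion reaches C7 of the C7–C8 epoxide in a 5-exo sense. Opening with inversion gives the trans lactone and uncovers the C8 hydroxyl with the configuration the epoxide had. No free lactone enolate is needed, and the O6 ester serves as tether and as future ring.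

17 from 15 and 16. The O6–C12 ester bond is cut.

15 from 14. The C7–C8 epoxide is traced to the E alkene of the racemic bis-allylic alcohol. A Sharpless epoxidation run as a kinetic resolution fixes C6, C7 and C8 together: only the S carbinol is epoxidised quickly, on the face that leads to the erythro 6R,7R,8R epoxy alcohol.

14 from 10 and 11 (through 12 and 13). The C6–C7 bond is cut: an E alkenyl metal made from alkyne 11 adds to enal 10, and C9 arrives as a protected primary alcohol.

10 from 9, 8, 7, 6 and 5. These are functional-group changes: the C6 aldehyde from the allylic acetate, the O14 silyl ether from the alcohol, that from the α-iodo enal 6, and 6 from enal 5. Iodine is placed on C10 by α-iodination of the enal, whose E geometry becomes the Z iodoalkene.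

5 from 4. The C1=C10 bond is cut; a two-carbon Wittig homologation brings in C10 and C14.

4 from 2 from 1 (through 3). The C1 aldehyde comes from cleaving the terminal trisubstituted alkene of 1. Compound 1 already holds C6–C5=C4(C15)–C3–C2–C1 with the Z alkene in place, so the C4=C5 geometry is bought, not made.

## Alternatives that were turned down

Alternative 1: the lactone is disconnected last, at C12–O6 and C11–C12. The ring-closed homopropargylic alcohol A2 (free C6 hydroxyl, ethynyl group on C7, O9/O14 tied as an acetonide) would be treated with PdCl2 and thiourea under CO to give the acetonide A1 by hydroxyl-directed cyclocarbonylation.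
- For it: the Michael acceptor appears only at the end and is never carried through acylation, oxidation or ring closure, and the C6/C7 relationship is fixed before the lactone forms. On this point it is stronger than the chosen route, which carries the methylene lactone through five steps.
- Against it: the ten-membered ring of A2 must be made without the lactone, a macrocyclisation this plan does not solve and one that lacks the trans-fused five-membered ring to fold the chain. Divalent palladium under CO meets a doubly allylic C6 alcohol, two trisubstituted alkenes and an angelate, so ionisation at C6, alkene isomerisation and other carbonylation modes compete. The final acetonide hydrolysis needs acid next to the allylic C6–O bond of the lactone.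
- Comparison: the chosen strategy spends its risk on one ring-forming step that also sets C9, after a lactone synthesis whose stereochemistry comes from an epoxide, and ends with a neutral desilylation.

Alternative 2: the ring is cut at the sp3–sp3 bond C2–C3. The acyclic bromo sulfone A4 would be deprotonated at C2 with KN(Si(CH3)3)2 under high dilution, and the sulfonyl-stabilised allyl anion would displace the C3 allylic bromide to give the ten-membered sulfone A3.
- For it: the new bond is remote from all four stereocenters, nothing stereochemical has to be controlled in the ring closure, and sulfone alkylation is a proven way to close medium carbocycles. As a pure ring closure it is probably the more robust of the two.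
- Against it: the strong base rules out lactone and angelate, so A3 carries five protecting groups. After ring closure the sulfone must be removed reductively (with the risk of shifting or isomerising the C1=C10 allyl system), C12 oxidised and lactonised, O8 acylated and O9/O14 released, about seven further steps. The allyl sulfone anion can also alkylate at its γ terminus, and the Z allylic bromide can react in the SN2' sense.
- Comparison: the chosen key step closes the ring one step from the target with both acyl groups in place; the price is that C9 must be controlled during ring closure.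

Alternative 3: the ten-membered ring is revealed from a cis-decalin by breaking the transannular C4–C9 bond. The C9 alkoxide of the mesylate A6, made with KOC(CH3)3, would fragment: C4–C9 breaks, C9 becomes a ketone, C4=C5 forms and the C5 mesylate leaves, giving the Z,Z-cyclodecadienone A5.
- For it: the ring is unveiled and not closed, so there is no entropic penalty, and the Z geometry of C4=C5 follows stereospecifically from the antiperiplanar arrangement in the cis-fused bicycle. On both counts it is stronger than a macrocyclisation.
- Against it: A6 needs five stereocenters, three of which (C4, C5, C9) exist only to be destroyed. A5 has C8 as a methylene group and C9 as a ketone, so C8 oxygenation next to the ketone, stereoselective C9 reduction, lactone construction from the C11–C13 unit and angeloylation would all have to be done on a flexible cyclodecadienone prone to transannular reactions.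
- Comparison: the chosen strategy sets C6–C8 on an open chain where acyclic stereocontrol is dependable, and the ring closure itself creates C9 at the right oxidation level.

Key step: step 16

## Route

Step 1
Reactants: 1 neryl acetate
Product: 2 6,7-epoxyneryl acetate (racemic at the oxirane carbon)
Conditions: mCPBA, CH2Cl2, 0 °C
Reagents that add atoms: mCPBA (3-chloroperoxybenzoic acid), O=C(OO)c1cccc(Cl)c1
Why: Peracid epoxidation is electrophilic and goes to the more electron-rich distal alkene; the 2,3-alkene is deactivated by the allylic acetate. The new stereocenter is destroyed in step 2, so it needs no control.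

Step 2
Reactants: 2 6,7-epoxyneryl acetate
Product: 4 (2Z)-3-methyl-6-oxohex-2-en-1-yl acetate, via vicinal diol 3 (not isolated)
Conditions: H5IO6, THF/H2O, 0 °C
Reagents that add atoms: none
Why: Periodic acid hydrates the epoxide at its tertiary carbon to diol 3 and cleaves the glycol (Malaprade cleavage), so the epoxide oxygen stays on the aldehyde carbon and acetone is lost. The Z alkene and the acetate are untouched at 0 °C.

Step 3
Reactants: 4 (2Z)-3-methyl-6-oxohex-2-en-1-yl acetate
Product: 5 (2Z,6E)-3-methyl-8-oxoocta-2,6-dien-1-yl acetate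
Conditions: Ph3P=CHCHO, toluene, 80 °C
Reagents that add atoms: (triphenylphosphoranylidene)acetaldehyde, O=CC=P(c1ccccc1)(c1ccccc1)c1ccccc1
Why: Wittig reaction of a stabilised formyl ylide with an unhindered aliphatic aldehyde gives the E enal and brings in C10 and C14. A small excess of ylide and moderate temperature limit a second homologation.

Step 4
Reactants: 5 (2Z,6E)-3-methyl-8-oxoocta-2,6-dien-1-yl acetate
Product: 6 (2Z,6Z)-7-iodo-3-methyl-8-oxoocta-2,6-dien-1-yl acetate
Conditions: I2, K2CO3, DMAP (cat.), THF/H2O, 0→23 °C
Reagents that add atoms: iodine, II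
Why: Nucleophile-catalysed α-iodination (conjugate addition of DMAP, iodination of the enolate, elimination; the halogen counterpart of a Baylis–Hillman sequence) puts iodine on C10. The chain stays trans to the formyl group and is therefore cis to iodine, which is the Z iodoalkene needed at C1=C10.

Step 5
Reactants: 6 (2Z,6Z)-7-iodo-3-methyl-8-oxoocta-2,6-dien-1-yl acetate
Product: 7 (2Z,6Z)-8-hydroxy-7-iodo-3-methylocta-2,6-dien-1-yl acetate
Conditions: NaBH4, CeCl3·7H2O, MeOH, −20 °C
Reagents that add atoms: none
Why: Luche reduction gives clean 1,2-reduction of the α-iodo enal without touching the acetate or the C–I bond.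

Step 6
Reactants: 7 (2Z,6Z)-8-hydroxy-7-iodo-3-methylocta-2,6-dien-1-yl acetate
Product: 8 (2Z,6Z)-8-[(tert-butyldimethylsilyl)oxy]-7-iodo-3-methylocta-2,6-dien-1-yl acetate
Conditions: TBSCl, imidazole, CH2Cl2, 0→23 °C
Reagents that add atoms: TBSCl (tert-butyldimethylsilyl chloride), CC(C)(C)[Si](C)(C)Cl
Why: Standard silylation of a primary allylic alcohol; the silyl ether keeps O14 masked until the last step.

Step 7
Reactants: 8 (2Z,6Z)-8-[(tert-butyldimethylsilyl)oxy]-7-iodo-3-methylocta-2,6-dien-1-yl acetate
Product: 9 (2Z,6Z)-8-[(tert-butyldimethylsilyl)oxy]-7-iodo-3-methylocta-2,6-dien-1-ol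
Conditions: K2CO3 (cat.), MeOH, 0 °C
Reagents that add atoms: none
Why: Mild methanolysis removes only the acetate; the silyl ether and the alkenyl iodide are stable to carbonate in methanol at 0 °C.

Step 8
Reactants: 9 (2Z,6Z)-8-[(tert-butyldimethylsilyl)oxy]-7-iodo-3-methylocta-2,6-dien-1-ol
Product: 10 (2Z,6Z)-8-[(tert-butyldimethylsilyl)oxy]-7-iodo-3-methylocta-2,6-dienal
Conditions: TEMPO (cat.), PhI(OAc)2, CH2Cl2, 23 °C
Reagents that add atoms: none
Why: Oxoammonium oxidation converts Z allylic alcohols of the nerol type to Z enals without Z/E isomerisation or over-oxidation. No metal or base that could touch the C–I bond is present.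

Step 9
Reactants: 11 4-methoxybenzyl propargyl ether; 10 (2Z,6Z)-8-[(tert-butyldimethylsilyl)oxy]-7-iodo-3-methylocta-2,6-dienal
Product: 14 rac-(2E,5Z,9Z)-11-[(tert-butyldimethylsilyl)oxy]-10-iodo-1-[(4-methoxybenzyl)oxy]-6-methylundeca-2,5,9-trien-4-ol, via alkenylzirconocene chloride 12 (not isolated), via alkenyl(methyl)zinc 13 (not isolated)
Conditions: Cp2Zr(H)Cl, CH2Cl2, 23 °C; Zn(CH3)2, −65 °C; then 10, 0 °C
Reagents that add atoms: none
Why: Hydrozirconation of the terminal alkyne is syn and puts zirconium at the terminus, giving the E alkenyl metal; transmetalation to zinc gives a reagent that adds 1,2 to the enal and neither exchanges with the alkenyl iodide nor attacks the silyl ether. No control is attempted at C6 because the racemate is resolved in step 10.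

Step 10
Reactants: 14 racemic bis-allylic alcohol
Product: 15 (1R,2Z,6Z)-8-[(tert-butyldimethylsilyl)oxy]-7-iodo-1-[(2R,3R)-3-{[(4-methoxybenzyl)oxy]methyl}oxiran-2-yl]-3-methylocta-2,6-dien-1-ol
Conditions: Ti(OiPr)4, diisopropyl D-(−)-tartrate, tBuOOH (0.5 equiv), 4 Å MS, CH2Cl2, −20 °C
Reagents that add atoms: tert-butyl hydroperoxide, CC(C)(C)OO
Why: Sharpless asymmetric epoxidation used as a kinetic resolution: with the D-(−)-tartrate the S carbinol is the fast enantiomer and is epoxidised at the E C7=C8 alkene on the face that gives the erythro 6R,7R,8R epoxy alcohol, so three stereocenters are fixed at once. The R carbinol is mismatched for this alkene, and its other allylic alkene (C4=C5) carries a cis substituent that also makes it slow, so it should remain and be separated.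

Step 11
Reactants: 15 epoxy alcohol; 16 (diethoxyphosphoryl)acetic acid
Product: 17 (diethoxyphosphoryl)acetate of 15 at O6
Conditions: DCC, DMAP (cat.), CH2Cl2, 0→23 °C
Reagents that add atoms: none
Why: Steglich esterification of the secondary alcohol under neutral conditions leaves the epoxide intact and hangs C11 and C12 on O6.

Step 12
Reactants: 17 epoxy phosphonoacetate
Product: 19 (4R,5R)-4-[(1S)-1-hydroxy-2-[(4-methoxybenzyl)oxy]ethyl]-5-[(1Z,5Z)-7-[(tert-butyldimethylsilyl)oxy]-6-iodo-2-methylhepta-1,5-dien-1-yl]-3-methylideneoxolan-2-one, via phosphono lactone 18 (not isolated)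
Conditions: NaH, THF, 0→45 °C; then (CH2O)n, 23 °C
Reagents that add atoms: formaldehyde (from paraformaldehyde), C=O
Why: The phosphonate-stabilised C11 carbanion, tethered through the O6 ester, opens the epoxide at C7 by 5-exo-tet SN2 attack (lactone annulation of an epoxy alcohol ester by a tethered stabilised enolate). In the erythro ester the conformer with C5 anti to C8 has O6 anti to the epoxide C7–O bond, so backside attack is easy; inversion at C7 gives the trans lactone and C8 keeps the epoxide oxygen. The C8 alkoxide is quenched by the acidic α-phosphono C–H of 18, and the resulting enolate undergoes Horner–Wadsworth–Emmons methylenation with formaldehyde in the same flask.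

Step 13
Reactants: 20 angelic acid; 19 methylene lactone alcohol
Product: 22 O8-angelate of 19, via mixed anhydride 21 (not isolated)
Conditions: 2,4,6-Cl3C6H2COCl, Et3N, toluene, 23 °C; then 19, 75 °C (no DMAP)
Reagents that add atoms: none
Why: Yamaguchi-type mixed-anhydride acylation: the alcohol attacks the unhindered angeloyl carbonyl of 21. Leaving out the nucleophilic catalyst avoids the addition–elimination pathway that turns angelates into tiglates and would also add to the methylene lactone.

Step 14
Reactants: 22 angelate 4-methoxybenzyl ether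
Product: 23 (1S)-2-hydroxy-1-[(2R,3S)-2-[(1Z,5Z)-7-[(tert-butyldimethylsilyl)oxy]-6-iodo-2-methylhepta-1,5-dien-1-yl]-4-methylidene-5-oxooxolan-3-yl]ethyl (2Z)-2-methylbut-2-enoate
Conditions: DDQ, CH2Cl2/pH 7 buffer, 0 °C
Reagents that add atoms: none
Why: DDQ removes the 4-methoxybenzyl ether by benzylic hydride abstraction and hydrolysis. The buffered neutral medium leaves silyl ether, iodide and both esters alone and gives the angelate no acid or base with which to migrate to O9.

Step 15
Reactants: 23 primary alcohol
Product: 24 (1S)-2-oxo-1-[(2R,3S)-2-[(1Z,5Z)-7-[(tert-butyldimethylsilyl)oxy]-6-iodo-2-methylhepta-1,5-dien-1-yl]-4-methylidene-5-oxooxolan-3-yl]ethyl (2Z)-2-methylbut-2-enoate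
Conditions: Dess–Martin periodinane, CH2Cl2, 0→23 °C
Reagents that add atoms: none
Why: Dess–Martin oxidation of the primary alcohol under non-basic conditions gives the α-acyloxy aldehyde without epimerising C8; the aldehyde is used at once.

Step 16
Reactants: 24 seco iodo aldehyde
Product: 26 14-O-tert-butyldimethylsilyl ether of 27, via alkenylchromium dichloride 25 (not isolated)
Conditions: CrCl2 (excess), NiCl2 (cat.), DMSO, 23 °C, slow addition to 0.002 M
Reagents that add atoms: none
Why: CrCl2 reduces NiCl2 to zerovalent nickel, which inserts into the C10–I bond of 24 with retention of the Z geometry; transmetalation to trivalent chromium gives the alkenylchromium 25, which adds to the C9 aldehyde. The closest known reaction type is the Nozaki–Hiyama–Kishi macrocyclisation of alkenyl iodides onto aldehydes. The ten-membered carbocycle closes by intramolecular 1,2-carbonyl addition in a 10-exo-trig mode, forming C9–C10. The new C9 stereocenter is controlled by the adjacent C8 centre: Felkin–Anh attack anti to the C8–O bond of the angelate should give the 8,9-anti (9R) carbinol, and the trans lactone and the two Z alkenes limit the ring-forming conformers so that this preference is expected to be kept. The step needs ring closure to beat intermolecular coupling, which high dilution with slow addition and the folded chain are meant to secure. It also needs selectivity for the aldehyde over lactone, angelate and exocyclic enoate, which the low basicity and carbonyl selectivity of organochromium reagents provide, and the epimerisable C8 centre sees no base. The C1=C10 geometry is inherited from the iodide because insertion and transmetalation are stereoretentive.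

Step 17
Reactants: 26 14-O-silyl ether
Product: 27 target, (3aS,4S,5R,6Z,10Z,11aR)-5-hydroxy-6-(hydroxymethyl)-10-methyl-3-methylidene-2-oxo-2,3,3a,4,5,8,9,11a-octahydrocyclodeca[b]furan-4-yl (2Z)-2-methylbut-2-enoate
Conditions: HF·pyridine, pyridine, THF, 0→23 °C
Reagents that add atoms: none
Why: Fluoride cleaves the primary allylic silyl ether. Buffered HF·pyridine is not basic enough for conjugate addition or acyl migration and not acidic enough to ionise the allylic lactone.

## Compound list

1 | neryl acetate, (2Z)-3,7-dimethylocta-2,6-dien-1-yl acetate | CC(C)=CCC/C(C)=C\COC(C)=O | starting material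
2 | (2Z)-5-(3,3-dimethyloxiran-2-yl)-3-methylpent-2-en-1-yl acetate (racemic at the oxirane carbon) | CC(=O)OC/C=C(/C)CCC1OC1(C)C | intermediate
3 | (2Z)-6,7-dihydroxy-3,7-dimethyloct-2-en-1-yl acetate (racemic) | CC(=O)OC/C=C(/C)CCC(O)C(C)(C)O | intermediate
4 | (2Z)-3-methyl-6-oxohex-2-en-1-yl acetate | CC(=O)OC/C=C(/C)CCC=O | intermediate
5 | (2Z,6E)-3-methyl-8-oxoocta-2,6-dien-1-yl acetate | CC(=O)OC/C=C(/C)CC/C=C/C=O | intermediate
6 | (2Z,6Z)-7-iodo-3-methyl-8-oxoocta-2,6-dien-1-yl acetate | CC(=O)OC/C=C(/C)CC/C=C(\I)C=O | intermediate
7 | (2Z,6Z)-8-hydroxy-7-iodo-3-methylocta-2,6-dien-1-yl acetate | CC(=O)OC/C=C(/C)CC/C=C(\I)CO | intermediate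
8 | (2Z,6Z)-8-[(tert-butyldimethylsilyl)oxy]-7-iodo-3-methylocta-2,6-dien-1-yl acetate | CC(=O)OC/C=C(/C)CC/C=C(\I)CO[Si](C)(C)C(C)(C)C | intermediate
9 | (2Z,6Z)-8-[(tert-butyldimethylsilyl)oxy]-7-iodo-3-methylocta-2,6-dien-1-ol | OC/C=C(/C)CC/C=C(\I)CO[Si](C)(C)C(C)(C)C | intermediate
10 | (2Z,6Z)-8-[(tert-butyldimethylsilyl)oxy]-7-iodo-3-methylocta-2,6-dienal | O=C/C=C(/C)CC/C=C(\I)CO[Si](C)(C)C(C)(C)C | intermediate
11 | 1-methoxy-4-[(prop-2-yn-1-yloxy)methyl]benzene (4-methoxybenzyl propargyl ether) | C#CCOCc1ccc(OC)cc1 | starting material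
12 | chloridobis(cyclopentadienyl)[(1E)-3-[(4-methoxybenzyl)oxy]prop-1-en-1-yl]zirconium | COc1ccc(COC/C=C/[Zr](Cl)(C2C=CC=C2)C2C=CC=C2)cc1 | intermediate
13 | methyl[(1E)-3-[(4-methoxybenzyl)oxy]prop-1-en-1-yl]zinc | COc1ccc(COC/C=C/[Zn]C)cc1 | intermediate
14 | rac-(2E,5Z,9Z)-11-[(tert-butyldimethylsilyl)oxy]-10-iodo-1-[(4-methoxybenzyl)oxy]-6-methylundeca-2,5,9-trien-4-ol | COc1ccc(COC/C=C/C(O)/C=C(/C)CC/C=C(\I)CO[Si](C)(C)C(C)(C)C)cc1 | intermediate
15 | (1R,2Z,6Z)-8-[(tert-butyldimethylsilyl)oxy]-7-iodo-1-[(2R,3R)-3-{[(4-methoxybenzyl)oxy]methyl}oxiran-2-yl]-3-methylocta-2,6-dien-1-ol | COc1ccc(COC[C@H]2O[C@@H]2[C@H](O)/C=C(/C)CC/C=C(\I)CO[Si](C)(C)C(C)(C)C)cc1 | intermediate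
16 | (diethoxyphosphoryl)acetic acid | CCOP(=O)(CC(=O)O)OCC | starting material
17 | (1R,2Z,6Z)-8-[(tert-butyldimethylsilyl)oxy]-7-iodo-1-[(2R,3R)-3-{[(4-methoxybenzyl)oxy]methyl}oxiran-2-yl]-3-methylocta-2,6-dien-1-yl (diethoxyphosphoryl)acetate | COc1ccc(COC[C@H]2O[C@@H]2[C@H](OC(=O)CP(=O)(OCC)OCC)/C=C(/C)CC/C=C(\I)CO[Si](C)(C)C(C)(C)C)cc1 | intermediate
18 | diethyl [(4R,5R)-4-[(1S)-1-hydroxy-2-[(4-methoxybenzyl)oxy]ethyl]-5-[(1Z,5Z)-7-[(tert-butyldimethylsilyl)oxy]-6-iodo-2-methylhepta-1,5-dien-1-yl]-2-oxooxolan-3-yl]phosphonate (both C3 epimers) | COc1ccc(COC[C@@H](O)[C@H]2C(P(=O)(OCC)OCC)C(=O)O[C@@H]2/C=C(/C)CC/C=C(\I)CO[Si](C)(C)C(C)(C)C)cc1 | intermediate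
19 | (4R,5R)-4-[(1S)-1-hydroxy-2-[(4-methoxybenzyl)oxy]ethyl]-5-[(1Z,5Z)-7-[(tert-butyldimethylsilyl)oxy]-6-iodo-2-methylhepta-1,5-dien-1-yl]-3-methylideneoxolan-2-one | COc1ccc(COC[C@@H](O)[C@H]2C(=C)C(=O)O[C@@H]2/C=C(/C)CC/C=C(\I)CO[Si](C)(C)C(C)(C)C)cc1 | intermediate
20 | angelic acid, (2Z)-2-methylbut-2-enoic acid | C/C=C(/C)C(=O)O | starting material
21 | (2Z)-2-methylbut-2-enoic 2,4,6-trichlorobenzoic anhydride | C/C=C(/C)C(=O)OC(=O)c1c(Cl)cc(Cl)cc1Cl | intermediate
22 | (1S)-2-[(4-methoxybenzyl)oxy]-1-[(2R,3S)-2-[(1Z,5Z)-7-[(tert-butyldimethylsilyl)oxy]-6-iodo-2-methylhepta-1,5-dien-1-yl]-4-methylidene-5-oxooxolan-3-yl]ethyl (2Z)-2-methylbut-2-enoate | COc1ccc(COC[C@@H](OC(=O)/C(C)=C\C)[C@H]2C(=C)C(=O)O[C@@H]2/C=C(/C)CC/C=C(\I)CO[Si](C)(C)C(C)(C)C)cc1 | intermediate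
23 | (1S)-2-hydroxy-1-[(2R,3S)-2-[(1Z,5Z)-7-[(tert-butyldimethylsilyl)oxy]-6-iodo-2-methylhepta-1,5-dien-1-yl]-4-methylidene-5-oxooxolan-3-yl]ethyl (2Z)-2-methylbut-2-enoate | OC[C@@H](OC(=O)/C(C)=C\C)[C@H]1C(=C)C(=O)O[C@@H]1/C=C(/C)CC/C=C(\I)CO[Si](C)(C)C(C)(C)C | intermediate
24 | (1S)-2-oxo-1-[(2R,3S)-2-[(1Z,5Z)-7-[(tert-butyldimethylsilyl)oxy]-6-iodo-2-methylhepta-1,5-dien-1-yl]-4-methylidene-5-oxooxolan-3-yl]ethyl (2Z)-2-methylbut-2-enoate (seco iodo aldehyde) | O=C[C@@H](OC(=O)/C(C)=C\C)[C@H]1C(=C)C(=O)O[C@@H]1/C=C(/C)CC/C=C(\I)CO[Si](C)(C)C(C)(C)C | intermediate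
25 | Z alkenylchromium dichloride formed from 24 at C10 (trivalent chromium) | O=C[C@@H](OC(=O)/C(C)=C\C)[C@H]1C(=C)C(=O)O[C@@H]1/C=C(/C)CC/C=C(/CO[Si](C)(C)C(C)(C)C)[Cr](Cl)Cl | intermediate
26 | (3aS,4S,5R,6Z,10Z,11aR)-6-{[(tert-butyldimethylsilyl)oxy]methyl}-5-hydroxy-10-methyl-3-methylidene-2-oxo-2,3,3a,4,5,8,9,11a-octahydrocyclodeca[b]furan-4-yl (2Z)-2-methylbut-2-enoate | C=C1C(=O)O[C@@H]2/C=C(/C)CC/C=C(/CO[Si](C)(C)C(C)(C)C)[C@@H](O)[C@@H](OC(=O)/C(C)=C\C)[C@@H]12 | intermediate
27 | (3aS,4S,5R,6Z,10Z,11aR)-5-hydroxy-6-(hydroxymethyl)-10-methyl-3-methylidene-2-oxo-2,3,3a,4,5,8,9,11a-octahydrocyclodeca[b]furan-4-yl (2Z)-2-methylbut-2-enoate | C=C1C(=O)O[C@@H]2/C=C(/C)CC/C=C(/CO)[C@@H](O)[C@@H](OC(=O)/C(C)=C\C)[C@@H]12 | target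

## Step count and weak points

Total step count: 17. Longest linear sequence: 17 steps (1 to 27); 11, 16 and 20 are purchased and enter directly.

Least certain steps:

Step 16 (key step). Two processes threaten it. Intermolecular coupling can outrun closure of a strained ten-membered ring with two cis alkenes and give oligomers. The facial selectivity at C9 can also be poor if the preferred ring-forming conformer opposes the Felkin–Anh preference set by C8. Fallback: the route sets out from 24 and accepts whatever C9 mixture the ring closure gives, 26 together with the 9-epi carbinol F1. The mixture is oxidised with Dess–Martin periodinane to the cross-conjugated C9 enone F2, which is reduced under reagent control (oxazaborolidine-catalysed borane reduction, Corey–Bakshi–Shibata) to return to 26. Control of C9 is thereby moved from the C–C bond formation to a ketone reduction.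

Step 12. The doubly stabilised phosphonoacetate anion is a weak nucleophile, so epoxide opening may be slow. If heating is then needed, the phosphoryl group can transfer to the new C8 alkoxide and the chain can close to a cyclopropane (the Wadsworth–Emmons cyclopropanation pathway), or the alkoxide can translactonise to the cis 8,12-lactone. Fallback with a more nucleophilic tethered enolate: from 15, esterification with (phenylthio)acetic acid (DCC, DMAP) gives the (phenylthio)acetate F3. LiN(Si(CH3)3)2 in THF closes the α-phenylthio lactone F4 by the same 5-exo opening. A second deprotonation and C-methylation with CH3I gives the α-methyl-α-phenylthio lactone F5, with the methyl group entering trans to the C7 side chain. Oxidation at sulfur with NaIO4 gives the sulfoxide F6, and thermal syn-elimination, which can only use a methyl hydrogen because H7 is trans to sulfur, returns to 19.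

Step 10. The resolution can lose selectivity in three ways: slow epoxidation of the wanted enantiomer next to the bulky Z alkenyl group, competing epoxidation of C4=C5 in the unwanted enantiomer, and Lewis-acid ionisation of the doubly allylic alcohol. At best half of 14 is used. Fallback that sets C6 before the epoxidation: from 10, enantioselective addition of alkyne 11 with Zn(CH3)2 and the ProPhenol ligand (the ligand enantiomer that gives the R carbinol) gives the (4R) propargylic alcohol F7. Trans reduction with NaAlH2(OCH2CH2OCH3)2 at low temperature gives the (4S) E allylic alcohol F8, and the same titanium–tartrate epoxidation, now matched and run to full conversion, returns to 15.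

Step 13. The hindered C8 hydroxyl may acylate only slowly without a nucleophilic catalyst, and on prolonged heating the angeloyl group can isomerise to the tiglate. Fallback that builds the Z enoate on the substrate: from 19, esterification with 2-(diphenoxyphosphoryl)propanoic acid (DCC, DMAP) gives the phosphonopropionate F9. A Z-selective Horner–Wadsworth–Emmons reaction of the Ando type with acetaldehyde (NaH, THF, −78→0 °C) forms the angelate double bond directly and returns to 22.

Step 4. The aqueous carbonate can hydrolyse the allylic acetate during the iodination, and reversible amine addition to an acyclic enal can leave the conversion incomplete. Fallback that avoids the enal: from 4, a Wittig olefination with the α-iodo ylide generated from [2-(tert-butyldimethylsilyloxy)ethyl]triphenylphosphonium iodide (deprotonation, iodination, second deprotonation) gives the Z iodoalkene 8 directly and replaces steps 3 to 6. This fallback makes no new compound (entry F0).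

## Further compounds

F1 | step 16 | 9-epi-26, (3aS,4S,5S,6Z,10Z,11aR)-6-{[(tert-butyldimethylsilyl)oxy]methyl}-5-hydroxy-10-methyl-3-methylidene-2-oxo-2,3,3a,4,5,8,9,11a-octahydrocyclodeca[b]furan-4-yl (2Z)-2-methylbut-2-enoate | C=C1C(=O)O[C@@H]2/C=C(/C)CC/C=C(/CO[Si](C)(C)C(C)(C)C)[C@H](O)[C@@H](OC(=O)/C(C)=C\C)[C@@H]12
F2 | step 16 | C9 enone, (3aS,4S,6Z,10Z,11aR)-6-{[(tert-butyldimethylsilyl)oxy]methyl}-10-methyl-3-methylidene-2,5-dioxo-2,3,3a,4,5,8,9,11a-octahydrocyclodeca[b]furan-4-yl (2Z)-2-methylbut-2-enoate | C=C1C(=O)O[C@@H]2/C=C(/C)CC/C=C(/CO[Si](C)(C)C(C)(C)C)C(=O)[C@@H](OC(=O)/C(C)=C\C)[C@@H]12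
F3 | step 12 | (phenylthio)acetate of 15 at O6 | COc1ccc(COC[C@H]2O[C@@H]2[C@H](OC(=O)CSc2ccccc2)/C=C(/C)CC/C=C(\I)CO[Si](C)(C)C(C)(C)C)cc1
F4 | step 12 | (4R,5R)-4-[(1S)-1-hydroxy-2-[(4-methoxybenzyl)oxy]ethyl]-5-[(1Z,5Z)-7-[(tert-butyldimethylsilyl)oxy]-6-iodo-2-methylhepta-1,5-dien-1-yl]-3-(phenylthio)oxolan-2-one (C3 epimers) | COc1ccc(COC[C@@H](O)[C@H]2C(Sc3ccccc3)C(=O)O[C@@H]2/C=C(/C)CC/C=C(\I)CO[Si](C)(C)C(C)(C)C)cc1
F5 | step 12 | 3-methyl-3-(phenylthio) analogue of F4 | COc1ccc(COC[C@@H](O)[C@H]2C(C)(Sc3ccccc3)C(=O)O[C@@H]2/C=C(/C)CC/C=C(\I)CO[Si](C)(C)C(C)(C)C)cc1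
F6 | step 12 | 3-methyl-3-(phenylsulfinyl) analogue of F4 | COc1ccc(COC[C@@H](O)[C@H]2C(C)(S(=O)c3ccccc3)C(=O)O[C@@H]2/C=C(/C)CC/C=C(\I)CO[Si](C)(C)C(C)(C)C)cc1
F7 | step 10 | (4R,5Z,9Z)-11-[(tert-butyldimethylsilyl)oxy]-10-iodo-1-[(4-methoxybenzyl)oxy]-6-methylundeca-5,9-dien-2-yn-4-ol | COc1ccc(COCC#C[C@H](O)/C=C(/C)CC/C=C(\I)CO[Si](C)(C)C(C)(C)C)cc1
F8 | step 10 | (2E,4S,5Z,9Z)-11-[(tert-butyldimethylsilyl)oxy]-10-iodo-1-[(4-methoxybenzyl)oxy]-6-methylundeca-2,5,9-trien-4-ol | COc1ccc(COC/C=C/[C@H](O)/C=C(/C)CC/C=C(\I)CO[Si](C)(C)C(C)(C)C)cc1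
F9 | step 13 | 2-(diphenoxyphosphoryl)propanoate of 19 at O8 (both epimers at the phosphonate carbon) | COc1ccc(COC[C@@H](OC(=O)C(C)P(=O)(Oc3ccccc3)Oc3ccccc3)[C@H]2C(=C)C(=O)O[C@@H]2/C=C(/C)CC/C=C(\I)CO[Si](C)(C)C(C)(C)C)cc1
F0 | step 4 | none | none
A1 | alternative 1 | 9,14-O-isopropylidene acetal of 27 | C=C1C(=O)O[C@@H]2/C=C(/C)CC/C=C3/COC(C)(C)O[C@H]3[C@@H](OC(=O)/C(C)=C\C)[C@@H]12
A2 | alternative 1 | ten-membered C6 carbinol with a C7 ethynyl group, the O8 angelate and the 9,14-acetonide | C#C[C@H]1[C@H](O)/C=C(/C)CC/C=C2/COC(C)(C)O[C@H]2[C@H]1OC(=O)/C(C)=C\C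
A3 | alternative 2 | ten-membered C2 phenyl sulfone (O6 and O12 silyl ethers, O8 4-methoxybenzyl ether, 9,14-acetonide) | C=C(CO[Si](C)(C)C(C)(C)C)[C@H]1[C@H](O[Si](C)(C)C(C)(C)C)/C=C(/C)CC(S(=O)(=O)c2ccccc2)/C=C2/COC(C)(C)O[C@H]2[C@H]1OCc1ccc(OC)cc1
A4 | alternative 2 | acyclic C3 allylic bromide with a C2 phenylsulfonyl group (seco form of A3) | BrC/C(C)=C\[C@@H](O[Si](C)(C)C(C)(C)C)[C@H](C(=C)CO[Si](C)(C)C(C)(C)C)[C@H](OCc1ccc(OC)cc1)[C@@H]1OC(C)(C)OC/C1=C/CS(=O)(=O)c1ccccc1
A5 | alternative 3 | Z,Z-cyclodecadien-9-one carrying C6 (triethylsilyl ether), C7 (C11–C13 unit with O12 4-methoxybenzyl ether) and C14 (silyl ether) | C=C(COCc1ccc(OC)cc1)[C@H]1[C@H](O[Si](CC)(CC)CC)/C=C(/C)CC/C=C(/CO[Si](C)(C)C(C)(C)C)C(=O)C1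
A6 | alternative 3 | cis-decalin with the C4–C9 fusion bond, C9 tertiary alcohol, C4 methyl and equatorial C5 mesylate | C[C@]12CCC=C(CO[Si](C)(C)C(C)(C)C)[C@@]1(O)C[C@@H](C(=C)COCc1ccc(OC)cc1)[C@H](O[Si](CC)(CC)CC)[C@H]2OS(C)(=O)=O
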